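The readings come from a simulation for an exercise, noise included.

The solution cannot hold at one moment the gas for the whole charge of the flask: saturation stands at 160 mM, less than the 0.28 M of starting material.

common to all: gas phase 160 mM (held)
- epsilon: starting material 0.14 M; run made earlier
- alpha: starting material 0.56 M; run made earlier
- flask: starting material 0.28 M; time 4.0 min

| run | time / min | target / % | starting material / % |
|---|---|---|---|
| epsilon | 0.333 | 30 | 5 |
| epsilon | 0.667 | 28 | 0 |
| epsilon | 1.50 | 26 | 0 |
| epsilon | 4.00 | 15 | 2 |
| alpha | 0.500 | 15 | 0 |
| alpha | 1.33 | 12 | 2 |
| alpha | 2.50 | 9 | 1 |
| alpha | 4.00 | 8 | 0 |

(readings scatter by 2 percentage points)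

- at the start none of the gas phase is in solution

- red: doubling the saturation concentration of gas phase, all else as stated
- violet: doubling the transfer coefficient of the gas phase, all else as stated

* the target standing at 4.0 min, as a percentage of the starting material charged
* concentration of dissolved gas in solution at 25 s, in percent of saturation
* the change that raises the amount of target at 4.0 min, in percent of the starting material charged most ("none" if none brings more than 2 percentage points) (red / violet / none)
* amount of target at 4.0 min, in percent of the starting material charged, after red

In the earlier runs the starting material reads 0% at 0.667 min in epsilon and 0% at 0.500 min in alpha, and the target falls from reading to reading. Two independent sets of readings give the rate of that fall. Epsilon's first and last target readings give 0.189 min⁻¹, and this reading is the first-order constant at which the standing target falls, the loss constant k. Alpha, with other readings and a charge of 0.56 M against 0.14 M, gives 0.180 min⁻¹, close to it, though its last reading of 8% carries an error of 2 percentage points. So k, as a reading with that scatter, is taken over to the flask.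

The flask's charge is the geometric middle of the two, so the geometric mean of the last readings, 15% and 8%, gives 11.0% at 4.0 min. The geometric mean of the first readings, 21.2%, placed near 25 s and carried forward by k, gives 10.8%. That way leans on epsilon's last reading too, so the agreement is partial.

Both runs held one saturation, so they cannot show whether k follows dissolved gas. If it does, red doubles k, and between 25 s and 4.0 min the target loses a further factor of 1.97. That factor is the crossing: red pays if the early target grows by more. The early gain under red is not reckoned here, and neither is a figure for the transfer.

The forecast gives 11% of target, dissolved gas at 80% of saturation at 25 s, red as the best change and 16% after it: “Doubling saturation raises dissolved gas whether or not transfer limits”. On red the forecast commits where the reckoning above stays conditional.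

The flask stands at 11.6% at 4.0 min, with dissolved gas at 65.7% of saturation at 25 s. Red moves the target by −4.5 points to 7.11% and violet moves it by 1.4 points, so the best change is none.

    gas phase ⇌ dissolved gas, rate k1*(csat - [dissolved gas]) (kL = 0.0990 s⁻¹)
    starting material + dissolved gas → target (k = 1.70 L mol⁻¹ s⁻¹)
    dissolved gas + target → over-reacted product (k = 0.0450 L mol⁻¹ s⁻¹)
    target ⇌ isomer of the product (K = 1.40, k = 0.140 s⁻¹)
    2 starting material → self-condensation product (k = 0.200 L mol⁻¹ s⁻¹)

From 22.8% at 0.400 min, the loss constant k carries the flask to 11.5% at 4.0 min. Carried back from 11.6%, the loss constant k gives 18.6% for the neighbour flask read at 1.5 min, which stands at 17.9%.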